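**Plan**

1. Numbering: the terpene carbons are numbered as in bornane (C1 methyl-bearing bridgehead, C2 the O–CH, C3 CH2, C4 bridgehead CH, C5 CH2, C6 the CH carrying the benzylic CH2, C7 CMe2); the bornane part is (1R,2S,4R,6S), i.e. the (+)-borneol series with O and CH2 both endo.
2. Retrosynthesis: the CHO is removed first (it sits on the only free aromatic position); then C1–C2 and C3–C4 are cut together. The five-membered ring C1–C6–C5–C4–C7 is a latent 1,5,5-trimethylcyclopentadiene and C2–C3 a two-carbon dienophile. Because the ether oxygen on C2 and the ArCH2 on C6 are both endo and 1,3 across C1, the arene itself (CH2–Car–Car–O) is a ready four-atom tether from diene C-2 to the dienophile, so one intramolecular [4+2] builds the bicyclo[2.2.1] six-membered ring and the seven-membered benzoxepine at once. Last, the ArO–CH=, ArC–CH2 and dienyl–CH2OH bonds are cut.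
3. Helper: the dienophile carries a temporary oxazolidinone carboximide on C3 (activation and two-point binding to a chiral copper catalyst); it is taken out afterwards by hydrolysis and radical decarboxylation.
4. Forward order: cyclopentenone → dienyl triflate → dienylmethanol; C-allylation of phlorisovalerophenone; oxa-Michael addition to a propioloyl imide; cycloaddition (both new rings); hydrogenation of C5=C6; helper removal; formylation.
5. Stereochemistry: C2 from the catalyst-controlled face of the dienophile; C1 and C4 from the tether-enforced endo topology of the suprafacial addition; C6 from exo-face hydrogenation, the only mode the seven-membered ring allows.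

Key step: step 8

Remark: the two hydroxyls ortho to the ketone are carried unprotected, on the assumption that a neutral, chelated phenol does not displace the bidentate imide from the copper catalyst.

**Route**

Step 1
Reactants: 1 4,4-dimethylcyclopent-2-en-1-one
Product: 3 4,4,5-trimethylcyclopent-2-en-1-one (racemic), via lithium enolate 2 (not isolated)
Conditions: LiN(i-Pr)2, THF, −78 °C; MeI, −78 → 0 °C
Reagents that add atoms: iodomethane, CI; lithium diisopropylamide, [Li+].CC(C)[N-]C(C)C (lithium in 2 only)
Why: C4 is quaternary, so kinetic deprotonation can only occur at C5, and alkylation of that enolate (enolate alkylation) installs the future C1 methyl group; the stereocentre formed here is erased in step 2.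

Step 2
Reactants: 3 4,4,5-trimethylcyclopent-2-en-1-one
Product: 5 2,3,3-trimethylcyclopenta-1,4-dien-1-yl trifluoromethanesulfonate, via lithium dienolate 4 (not isolated)
Conditions: LiN(i-Pr)2, THF, −78 → 0 °C; PhNTf2, 0 °C → rt
Reagents that add atoms: N-phenylbis(trifluoromethanesulfonimide), O=S(=O)(N(c1ccccc1)S(=O)(=O)C(F)(F)F)C(F)(F)F; lithium diisopropylamide, [Li+].CC(C)[N-]C(C)C (lithium in 4 only)
Why: the single remaining α-hydrogen gives one cross-conjugated dienolate, and its O-sulfonylation (enol triflate formation) fixes the 1,3-diene, which the quaternary CMe2 carbon protects from 1,5-hydrogen shifts and from fast dimerisation.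

Step 3
Reactants: 5 2,3,3-trimethylcyclopenta-1,4-dien-1-yl trifluoromethanesulfonate
Product: 6 (2,3,3-trimethylcyclopenta-1,4-dien-1-yl)methanol
Conditions: Bu3SnCH2OH, Pd(PPh3)4 (5 mol%), LiCl, 1,4-dioxane, 90 °C
Reagents that add atoms: (tributylstannyl)methanol, CCCC[Sn](CCCC)(CCCC)CO
Why: Stille coupling of an enol triflate with the hydroxymethyl stannane (chloride assists transmetalation) puts in the carbon that becomes the benzylic CH2 and gives the allylic alcohol directly.

Step 4
Reactants: 7 phloroglucinol; 8 3-methylbutanoyl chloride
Product: 9 3-methyl-1-(2,4,6-trihydroxyphenyl)butan-1-one (phlorisovalerophenone)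
Conditions: AlCl3, PhNO2/CH2Cl2, 0 → 40 °C; aq. HCl work-up
Reagents that add atoms: none
Why: Friedel–Crafts C-acylation of the symmetric triphenol should stop at the monoketone because the acyl group deactivates the ring, and it leaves two equivalent free ring positions and one unique hydroxyl para to the ketone.

Step 5
Reactants: 9 phlorisovalerophenone (threefold excess); 6 (2,3,3-trimethylcyclopenta-1,4-dien-1-yl)methanol
Product: 10 3-methyl-1-{2,4,6-trihydroxy-3-[(2,3,3-trimethylcyclopenta-1,4-dien-1-yl)methyl]phenyl}butan-1-one
Conditions: Pd(PPh3)4 (5 mol%), Et3B (30 mol%), THF, 40 °C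
Reagents that add atoms: none
Why: borane-assisted ionisation of the allylic alcohol gives a π-allyl palladium complex that the nucleophilic ring carbon of the phloroglucinol should attack at its unhindered CH2 terminus (Tsuji–Trost C-allylation of a benzene polyol), the other terminus being fully substituted and neopentyl, while the excess of 9 limits double allylation.

Step 6
Reactants: 11 propiolic acid; 12 1,3-oxazolidin-2-one
Product: 13 3-(prop-2-ynoyl)-1,3-oxazolidin-2-one
Conditions: DCC, DMAP (5 mol%), CH2Cl2, −10 °C → rt
Reagents that add atoms: none
Why: carbodiimide-mediated N-acylation of the oxazolidinone gives the alkynoyl imide that will supply C2, C3 and the temporary chelating group.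

Step 7
Reactants: 10 C-allylated triphenol; 13 3-(prop-2-ynoyl)-1,3-oxazolidin-2-one
Product: 14 3-[(2E)-3-{3,5-dihydroxy-4-(3-methylbutanoyl)-2-[(2,3,3-trimethylcyclopenta-1,4-dien-1-yl)methyl]phenoxy}prop-2-enoyl]-1,3-oxazolidin-2-one
Conditions: DABCO (10 mol%), CH2Cl2, 0 °C, slow addition of 13; product used at once
Reagents that add atoms: none
Why: the hydroxyl para to the ketone is the most acidic and the only one not tied up next to the carbonyl, so the amine-catalysed oxa-Michael addition to the activated alkyne should take place there and give the thermodynamically preferred E enol ether.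

Step 8
Reactants: 14 E-aryloxyacryloyl imide
Product: 15 born-5-ene cycloadduct: C1 methyl, C7 gem-dimethyl, 2-endo aryl ether oxygen and C6–CH2 on adjacent arene carbons (seven-membered benzoxepine), 3-exo (2-oxo-1,3-oxazolidin-3-yl)carbonyl, arene bearing 3-methylbutanoyl between two OH; bridgeheads as in (+)-borneol
Conditions: [Cu((S,S)-t-Bu-box)](SbF6)2 (10 mol%; t-Bu-box = 2,2'-(propane-2,2-diyl)bis[(4S)-4-tert-butyl-4,5-dihydro-1,3-oxazole]), CH2Cl2, −20 °C → rt
Reagents that add atoms: none
Why: Proposed new method: chelation of the two imide carbonyls to square-planar divalent copper lowers the LUMO of the s-cis (E)-3-aryloxyacryloyl unit, which then adds in a concerted, asynchronous, normal-demand [4+2] to the 1,5,5-trimethylcyclopentadiene held four atoms away, its O-bearing β-carbon bonding to the methyl-bearing diene terminus (C1–C2) and its α-carbon to the CH terminus (C3–C4). The closest known reaction types are the bis(oxazoline)–copper-catalysed Diels–Alder reactions of 3-(3-acyloxy- or 3-alkyl-acryloyl)oxazolidinones with cyclopentadiene, the same catalysis applied to tethered trienimides, and thermal type 2 intramolecular Diels–Alder reactions (tether on C-2 of the diene); untested is their combination on a 5,5-disubstituted cyclopentadiene with a push-pull dienophile. Two rings close: the cyclohexene C1–C2–C3–C4–C5–C6 forms by the [4+2] across the existing five-membered ring (giving the bicyclo[2.2.1]heptene), and the seven-membered benzoxepine O–C2–C1–C6–CH2–Car–Car is closed by the same C1–C2 bond in the bridged 1,3-mode of a type 2 cycloaddition. C2 is set by the catalyst (the tert-butyl group of the (S,S) ligand should cover the Si face of the α-carbon, so the diene adds to the Re,Re face of the alkene), C1 and C4 follow from suprafacial addition with the aryloxy group endo, and the temporary C3 centre (imide exo, trans to oxygen) is fixed by the E geometry. The step needs the 1,3 ("meta") regiochemistry, an endo oxygen and one enantioface: the tether secures the first two, because by a simple model only an endo oxygen bound to the diene terminus next to C6 lies within reach of the CH2–Car–Car–O unit (about 3 Å from CH2 to O in the transition state against nearly 5 Å for an exo oxygen), and the catalyst secures the third as long as the E geometry of 14 is kept, since the Z isomer would offer the opposite face of C2. The main strain is the exo imide under the lower C7 methyl group, which the Lewis-acid acceleration has to overcome.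

Step 9
Reactants: 15 born-5-ene cycloadduct
Product: 16 saturated imide: bornane with 6-endo CH2 (cis-bridged benzoxepine), 2-endo aryl ether oxygen and 3-exo (2-oxo-1,3-oxazolidin-3-yl)carbonyl
Conditions: H2 (1 atm), 10% Pd/C, EtOAc, rt
Reagents that add atoms: none
Why: heterogeneous syn-hydrogenation of the strained C5=C6 bond should occur from the exo face, because the endo face is covered by the arene and endo delivery would demand an impossible trans-bridged seven-membered ring, so the C6 hydrogen ends exo and the benzylic CH2 endo.

Step 10
Reactants: 16 saturated imide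
Product: 18 3-exo carboxylic acid of the benzoxepine-bridged bornane, via lithium peroxycarboxylate 17 (not isolated)
Conditions: LiOH, H2O2, THF/H2O (3:1), 0 °C; Na2SO3; then 1 M HCl
Reagents that add atoms: lithium hydroperoxide, [Li+].[O-]O, made in the flask from LiOH ([Li+].[OH-]) and hydrogen peroxide (OO)
Why: hydroperoxide attacks the exocyclic imide carbonyl selectively (standard oxazolidinone cleavage), releasing the helper ring at 0 °C without touching the chelated aryl ketone or the C2 ether.

Step 11
Reactants: 18 carboxylic acid
Product: 20 deformyl target (the target lacking the CHO group), via thiohydroxamate ester 19 (not isolated)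
Conditions: 1-hydroxypyridine-2(1H)-thione, DCC, CH2Cl2, 0 °C → rt, dark; then t-BuSH, visible light, rt
Reagents that add atoms: 1-hydroxypyridine-2(1H)-thione, ON1C=CC=CC1=S (its atoms are in 19 only)
Why: Barton reductive decarboxylation: the O-acyl thiohydroxamate fragments under light to CO2 and the secondary C3 radical, which should take hydrogen from the thiol faster than it can expel the β-aryloxy group, leaving the CH2 of the target (C3 is no stereocentre, and the alkene was saturated first so that the radical cannot close to a nortricyclene).

Step 12
Reactants: 20 deformyl target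
Product: 22 CNP0246493.1 (target), via iminium chloride 21 (not isolated)
Conditions: POCl3, DMF, EtOAc, 0 °C → rt; then H2O, 50 °C
Reagents that add atoms: N,N-dimethylformamide, CN(C)C=O (formyl carbon; the NMe2 group is in 21 only); phosphoryl chloride, O=P(Cl)(Cl)Cl (chloride of 21 only); water, O (aldehyde oxygen)
Why: Vilsmeier–Haack formylation can only strike the one remaining aromatic CH (ortho to OH and to the ether oxygen, para to OH), so no regiochemical choice exists, and low temperature with about one equivalent of reagent should keep the enolisable ketone side chain and the secondary alkyl aryl ether out of play.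

**Compound list**

1 | 4,4-dimethylcyclopent-2-en-1-one | CC1(C)CC(=O)C=C1 | starting material
2 | lithium 3,3-dimethylcyclopenta-1,4-dien-1-olate (enolate of 1) | [Li+].[O-]C1=CC(C)(C)C=C1 | intermediate
3 | 4,4,5-trimethylcyclopent-2-en-1-one (racemic) | CC1C(=O)C=CC1(C)C | intermediate
4 | lithium 2,3,3-trimethylcyclopenta-1,4-dien-1-olate (dienolate of 3) | [Li+].[O-]C1=C(C)C(C)(C)C=C1 | intermediate
5 | 2,3,3-trimethylcyclopenta-1,4-dien-1-yl trifluoromethanesulfonate | CC1=C(OS(=O)(=O)C(F)(F)F)C=CC1(C)C | intermediate
6 | (2,3,3-trimethylcyclopenta-1,4-dien-1-yl)methanol | CC1=C(CO)C=CC1(C)C | intermediate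
7 | phloroglucinol (benzene-1,3,5-triol) | Oc1cc(O)cc(O)c1 | starting material
8 | 3-methylbutanoyl chloride | CC(C)CC(=O)Cl | starting material
9 | 3-methyl-1-(2,4,6-trihydroxyphenyl)butan-1-one (phlorisovalerophenone) | CC(C)CC(=O)c1c(O)cc(O)cc1O | intermediate
10 | 3-methyl-1-{2,4,6-trihydroxy-3-[(2,3,3-trimethylcyclopenta-1,4-dien-1-yl)methyl]phenyl}butan-1-one | CC(C)CC(=O)c1c(O)cc(O)c(CC2=C(C)C(C)(C)C=C2)c1O | intermediate
11 | propiolic acid | C#CC(=O)O | starting material
12 | 1,3-oxazolidin-2-one | O=C1NCCO1 | starting material
13 | 3-(prop-2-ynoyl)-1,3-oxazolidin-2-one | C#CC(=O)N1CCOC1=O | intermediate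
14 | 3-[(2E)-3-{3,5-dihydroxy-4-(3-methylbutanoyl)-2-[(2,3,3-trimethylcyclopenta-1,4-dien-1-yl)methyl]phenoxy}prop-2-enoyl]-1,3-oxazolidin-2-one | CC(C)CC(=O)c1c(O)cc(O/C=C/C(=O)N2CCOC2=O)c(CC2=C(C)C(C)(C)C=C2)c1O | intermediate
15 | born-5-ene cycloadduct (2-endo aryl ether O and C6–CH2 bridged by the arene, 3-exo oxazolidinone carboximide, (+)-borneol bridgeheads) | CC(C)CC(=O)c1c(O)cc2c(c1O)CC1=C[C@@H]3[C@@H](C(=O)N4CCOC4=O)[C@H](O2)[C@@]1(C)C3(C)C | intermediate
16 | saturated imide (6-endo CH2, 2-endo O, 3-exo oxazolidinone carboximide) | CC(C)CC(=O)c1c(O)cc2c(c1O)C[C@@H]1C[C@@H]3[C@@H](C(=O)N4CCOC4=O)[C@H](O2)[C@@]1(C)C3(C)C | intermediate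
17 | lithium peroxycarboxylate of acid 18 | [Li+].CC(C)CC(=O)c1c(O)cc2c(c1O)C[C@@H]1C[C@@H]3[C@@H](C(=O)O[O-])[C@H](O2)[C@@]1(C)C3(C)C | intermediate
18 | 3-exo carboxylic acid of the benzoxepine-bridged bornane | CC(C)CC(=O)c1c(O)cc2c(c1O)C[C@@H]1C[C@@H]3[C@@H](C(=O)O)[C@H](O2)[C@@]1(C)C3(C)C | intermediate
19 | O-acyl thiohydroxamate (2-thioxopyridin-1(2H)-yl ester) of 18 | CC(C)CC(=O)c1c(O)cc2c(c1O)C[C@@H]1C[C@@H]3[C@@H](C(=O)ON4C=CC=CC4=S)[C@H](O2)[C@@]1(C)C3(C)C | intermediate
20 | deformyl target (target lacking CHO; (1R,2S,4R,6S) in bornane numbering) | CC(C)CC(=O)c1c(O)cc2c(c1O)C[C@@H]1C[C@@H]3C[C@H](O2)[C@@]1(C)C3(C)C | intermediate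
21 | aryl-methylidene dimethyliminium chloride of the target | CC(C)CC(=O)c1c(O)c(C=[N+](C)C)c2c(c1O)C[C@@H]1C[C@@H]3C[C@H](O2)[C@@]1(C)C3(C)C.[Cl-] | intermediate
22 | CNP0246493.1: (1R,2S,4R,6S)-bornane (bornane numbering) whose 2-endo oxygen and 6-endo CH2 sit on adjacent carbons of an arene that carries, going on from the ether carbon, CHO, OH, 3-methylbutanoyl and OH | CC(C)CC(=O)c1c(O)c(C=O)c2c(c1O)C[C@@H]1C[C@@H]3C[C@H](O2)[C@@]1(C)C3(C)C | target

**Step count and risks**

Total steps: 12. Longest linear sequence: 10 steps (1, 2, 3, 5, 7, 8, 9, 10, 11, 12).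

Steps most likely to fail:

Step 8 (Proposed new method). What may go wrong: poor turnover, because the imide must sit exo under the lower C7 methyl group; erosion of enantioselectivity by an uncatalysed background cycloaddition or by E/Z isomerisation of the push-pull alkene; competitive binding of the catalyst by the hydroxy ketone. The fallback replaces catalyst control by a covalently bound auxiliary and a separable pair of diastereomers, all by known reaction types. It sets out from 10 and comes back at 18. Propiolic acid 11 is coupled (DCC, cat. DMAP) to commercial (S)-4-benzyl-1,3-oxazolidin-2-one to give (S)-4-benzyl-3-(prop-2-ynoyl)-1,3-oxazolidin-2-one F1. DABCO-catalysed addition of 10 gives the E-aryloxyacryloyl imide of the auxiliary F2. Heating F2 in toluene (80–110 °C, thermal type 2 intramolecular Diels–Alder reaction) should give the two endo-oxygen adducts, which are now diastereomers, and the one with the required skeleton, the auxiliary-bearing cycloadduct F3, is separated by chromatography or crystallisation. Hydrogenation (H2, Pd/C) gives the saturated auxiliary imide F4, and LiOH/H2O2 cleavage returns to acid 18.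

Step 5. What may go wrong: double or dearomatising C-allylation, O-allylation, or loss of the π-allyl complex by β-hydride elimination toward a triene. The fallback changes from π-allyl chemistry to direct displacement. It sets out from 6 and comes back at 10. PBr3 (Et2O, −20 °C) converts 6 into 1-(bromomethyl)-2,3,3-trimethylcyclopenta-1,4-diene F5, which is used at once to C-alkylate an excess of 9 with K2CO3 in acetone, the classical C-prenylation protocol for acylphloroglucinols.

Step 12. What may go wrong: attack of the chloroiminium reagent on the enolisable hydroxy ketone side chain (chromone formation), or acid-induced ionisation of the secondary alkyl aryl ether. The fallback replaces electrophilic formylation by halogenation and cross-coupling. It sets out from 20 and comes back at 22. N-iodosuccinimide (MeCN, 0 °C) iodinates the only free aromatic position to give the aryl iodide F6, and palladium-catalysed reductive carbonylation (PdCl2(PPh3)2, CO, HCO2Na, DMF, 90 °C) converts F6 into 22.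

**Further compounds**

F1 | step 8 | (S)-4-benzyl-3-(prop-2-ynoyl)-1,3-oxazolidin-2-one | C#CC(=O)N1[C@@H](Cc2ccccc2)COC1=O
F2 | step 8 | E-aryloxyacryloyl imide of the auxiliary (analogue of 14) | CC(C)CC(=O)c1c(O)cc(O/C=C/C(=O)N2[C@@H](Cc3ccccc3)COC2=O)c(CC2=C(C)C(C)(C)C=C2)c1O
F3 | step 8 | auxiliary-bearing cycloadduct (analogue of 15) | CC(C)CC(=O)c1c(O)cc2c(c1O)CC1=C[C@@H]3[C@@H](C(=O)N4[C@@H](Cc5ccccc5)COC4=O)[C@H](O2)[C@@]1(C)C3(C)C
F4 | step 8 | saturated auxiliary imide (analogue of 16) | CC(C)CC(=O)c1c(O)cc2c(c1O)C[C@@H]1C[C@@H]3[C@@H](C(=O)N4[C@@H](Cc5ccccc5)COC4=O)[C@H](O2)[C@@]1(C)C3(C)C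
F5 | step 5 | 1-(bromomethyl)-2,3,3-trimethylcyclopenta-1,4-diene | CC1=C(CBr)C=CC1(C)C
F6 | step 12 | aryl iodide of 20 (iodine at the free aromatic position) | CC(C)CC(=O)c1c(O)c(I)c2c(c1O)C[C@@H]1C[C@@H]3C[C@H](O2)[C@@]1(C)C3(C)C
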